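## Structural features

The target is a C30 hexacycle: an abietane (rings A, B, C; C1 to C20) whose ring C is an 11-hydroxy-12-oxo para-quinone methide (C7=C8, C9=C11, C13=C14, C12=O), joined twice to a thujane (primed atoms), through C14–C4' and C7–C10'. C7, C8, C14, C4' and C10' thus form a cyclopentene (ring D) with C4' as spiro atom of the bicyclo[3.1.0]hexane. There are six stereocentres: C5 and C10 (trans A/B fusion, 5α-H, 10β-methyl), the secondary carbinol C10' (hydroxyl α), the quaternary C4', and the cyclopropane carbons C5' and C1'; C10', C4', C5' and C1' are contiguous. At C4' the arene carbon C14 lies on the same face of the thujane five-membered ring as the cyclopropane methylene C6' (the concave, more hindered face), and C10' lies on the open face; seen from ring D, C5' is α and C3' is β. Fragile groups are the quinone methide (nucleophiles add at C7, and acid can move the double bond to C6–C7 with formation of the catechol), any free catechol (air), and the cyclopropane (acid, above all when positive charge develops on C4'). The real difficulty is the fully substituted C4', bonded to a doubly ortho-substituted arene carbon on the hindered face; any reagent that delivers an aryl group from outside to a trigonal C4' would come in anti to C6' and give the wrong epimer. The key step uses the fact that C7 and C10' hang from the neighbouring ring C atoms C8 and C14 (through C4'), so carbonyl groups at C7 and C10' face each other across a five-membered gap. In addition, the quinone methide from C7 to O12 plus the C10' hydroxyl is a C7,C10' cis-diol of the catechol less one water, so no redox change is needed after the coupling.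

## Logic of the disconnections

**19 to 17.** Water is added back across C7 and O12 and both ring C oxygens are methylated; no C–C bond is cut. The quinone methide is the dehydration product of the para-hydroxybenzylic tertiary alcohol 18, and methyl ethers keep the arene electron-rich and inert in every earlier step. The gain is that the reactive quinone methide and the air-sensitive catechol disappear and a cis-1,2-diol appears on ring D. The demand is an ether cleavage that spares the cyclopropane and does not send the C7 cation to a C6=C7 alkene. A boron halide at low temperature with a proton scavenger is chosen; thiolates as a rule cleave only one ether of a catechol pair and add to quinone methides.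

**17 to 16.** The C7–C10' bond is cut, which opens ring D and removes the stereocentres C7 and C10'. A vicinal diol between a tertiary benzylic and a secondary carbon is the signature of a ketone–aldehyde reductive coupling. The gain is a keto aldehyde with only the four stereocentres from the chiral pool plus C4'. The demand is cis selectivity and no side reaction of the cyclopropane.

**16 to 14 (through 15).** The C14–C4' bond is cut and C14–C10' and C4'–O are restored (a retro 1,2-aryl shift), and the C7 carbonyl goes back to its dioxolane. An aryl group that migrates from C10' to C4' with inversion turns an easy anti epoxidation into the required syn aryl group, which intermolecular arylation of a C4' enolate could not do. The dioxolane is needed because a free C7 carbonyl beside the epoxide would capture it as a bicyclic ketal and would deactivate the migrating arene. The gain is a quaternary centre traced back to a trisubstituted alkene. The demand is that aryl migration outruns hydride shift and opening of the cyclopropylcarbinyl system.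

**14 to 13.** The two C–O bonds of the epoxide are cut. The gain is a plain alkene. The demand is attack on the face anti to C6'; the alkene geometry does not matter because C10' becomes trigonal again.

**13 to 9 and 12.** The C14–C10' bond is cut between an arene carbon and an alkene carbon, the most convergent cut of the molecule. It gives an aryl bromide and an alkenyl boronate, and avoids the four extra steps that a benzylic sulfone olefination would need. The demand is a cross-coupling at a doubly ortho-substituted bromide.

**12 to 11 to 10.** The C4'=C10' bond is cut (boron–Wittig on the ketone), and the ketone comes from the exocyclic alkene of 10 by ozonolysis. Both cyclopropane stereocentres come from 10 unchanged. The demand is only that the cyclopropane survives ozone and a lithium amide base.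

**9 to 8 to 7 to 6.** The dioxolane C–O bonds, the C7=O bond and the C14–Br bond are removed in turn. Bromination must come before the acyl group deactivates C14. The C7 oxidation is placed here, where only a robust bromoarene is present, and not late, where a peri quaternary centre, a cyclopropane and an aldehyde would all interfere.

**6 to 1.** C20 is returned from methyl to the carboxylic acid and the ethers to the free catechol. 1 supplies rings A, B, C, both ring C oxygens and C5/C10. The demand is a deoxygenation of the neopentyl C20 that avoids a C20 cation or sulfonate, which would trigger aryl migration and ring expansion; a Wolff–Kishner reduction of the aldehyde meets it.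

## Other disconnections considered

**Alternative 1:** The cut is C7–C8 and C9–C10, so rings B and D fall away together. Forward, a fluoride source would remove the silyl and triflate groups of A2, and the strained C8–C9 triple bond would be trapped by the tethered diene C7=C6–C5=C10 in an intramolecular aryne Diels–Alder reaction to give A1.
- In its favour: two C–C bonds, two rings and the C10 quaternary centre form in one step, and no abietane starting material is needed. On bonds formed per step it is better than the chosen plan.
- Against it here: A2 is a hexasubstituted benzene that already contains the C14–C4' quaternary centre, so the hardest problem is not avoided, only moved into a longer precursor synthesis. The facial sense at C10 must be relayed from C10' alone. A1 carries the C10' epimer, a C5=C6 alkene and C7–H, so hydrogenation to the trans fusion, inversion at C10', ether cleavage and oxidation to the quinone methide all remain.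
- Comparison: structurally the chosen plan takes C5 and C10 from 1 without risk, whereas A1 has to create them. Mechanistically both key steps are known reaction types and are equal on that point, but the pinacol fixes its two centres by ring constraint and chelation and the cycloaddition by remote induction. In step count the alternative is expected to be longer on both sides of its key step.

**Alternative 2:** The cut is C4–C5 and C9–C10 (rings A and B). Forward, a squalene–hopene cyclase variant would protonate the terminal alkene of the geranyl chain of A4 and close ring A and then ring B onto C9 of the catechol, a proton-initiated class two polyene cyclisation ending in a Friedel–Crafts step, to give A3.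
- In its favour: no protecting groups, C5 and C10 are set by the enzyme, C10' and C4' are already correct, and A3 needs only oxidation of the catechol and tautomerisation to reach the quinone methide. On the endgame and on protecting-group economy it is better than the chosen plan.
- Against it here: acceptance of a substrate whose terminating arene is fully substituted but for C9 and carries a spiro thujane is an open question that enzyme engineering would have to answer. A4 still contains ring D, C4', C10' and C7, which must be made first by chemistry no simpler than steps 8 to 13. The cationic cascade also runs close to the cyclopropane.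
- Comparison: structurally the chosen plan buys what the enzyme would make. Mechanistically a ketyl closure is easier to predict than an engineered cyclase. In step count the alternative could be equal or shorter after its key step but not before it.

**Alternative 3:** The cut is C5'–C6' and C1'–C6' (the cyclopropane). Forward, a Corey–Chaykovsky methylene transfer from a sulfoxonium ylide would add to C5' of enone A6 and close on C1' to give A5.
- In its favour: a known reaction type, with the abietane and ring D already in place. The acid-sensitive cyclopropane would appear only after all Lewis-acid chemistry; on that point it is better than the chosen plan, where the cyclopropane must survive the epoxide rearrangement and the ether cleavage.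
- Against it here: the configuration of C5' and C1' relative to C4' must be induced (the methylene has to enter on the face of C14), whereas the chosen plan takes both centres from 10. C5' is neopentyl-like and C1' bears isopropyl, a poor acceptor for a stabilised ylide. The C2' carbonyl must then be deleted next to the new cyclopropane, and A5 still has C7–H, so an oxidation is needed at the end. A6 also needs its own synthesis of a spiro cyclopentenone on C14.
- Comparison: structurally the chosen plan uses the chiral pool for the very centres this route must control. Mechanistically the two are equal in resting on a well-known step. In step count the alternative adds the carbonyl removal and the late oxidation.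

Key step: step 13

Assumption: the boron–Wittig olefination (step 9) is taken to place boron cis to C3' (E); any Z isomer is carried along, because the alkene geometry only affects C10', which becomes the trigonal aldehyde carbon in step 12.

## Route

Step 1
Reactants: 1 carnosic acid (11,12-dihydroxyabieta-8,11,13-trien-20-oic acid)
Product: 2 methyl 11,12-dimethoxyabieta-8,11,13-trien-20-oate
Conditions: MeI (excess), K2CO3, acetone, reflux, argon
Reagents that add atoms: iodomethane CI
Why: SN2 alkylation of the carboxylate and both phenoxides (Williamson ether synthesis and ester formation); argon prevents oxidation of the catechol before it is capped.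

Step 2
Reactants: 2 methyl 11,12-dimethoxyabieta-8,11,13-trien-20-oate
Product: 3 11,12-dimethoxyabieta-8,11,13-trien-20-ol
Conditions: LiAlH4, THF, reflux
Reagents that add atoms: none
Why: Hydride reduction of the hindered neopentyl ester to the primary alcohol; nothing else in the molecule is reducible.

Step 3
Reactants: 3 11,12-dimethoxyabieta-8,11,13-trien-20-ol
Product: 4 11,12-dimethoxyabieta-8,11,13-trien-20-al
Conditions: Dess–Martin periodinane, CH2Cl2, rt
Reagents that add atoms: none
Why: Neutral oxidation of the neopentyl alcohol to the aldehyde, which has no α-hydrogen and cannot epimerise or over-oxidise; no cation or leaving group is made at C20, so the arene cannot migrate.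

Step 4
Reactants: 4 11,12-dimethoxyabieta-8,11,13-trien-20-al
Product: 6 11,12-dimethoxyabieta-8,11,13-triene, via C20 hydrazone 5 (not isolated)
Conditions: N2H4·H2O, KOH, diethylene glycol, 130 °C then 210 °C
Reagents that add atoms: none
Why: Wolff–Kishner reduction (Huang-Minlon procedure) turns the non-enolisable aldehyde into the C20 methyl group through the hydrazone anion; aryl methyl ethers and the C5/C10 centres are untouched.

Step 5
Reactants: 6 11,12-dimethoxyabieta-8,11,13-triene
Product: 7 14-bromo-11,12-dimethoxyabieta-8,11,13-triene
Conditions: NBS, MeCN, 0 °C to rt, dark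
Reagents that add atoms: N-bromosuccinimide O=C1CCC(=O)N1Br
Why: Electrophilic aromatic bromination; C14 is the only unsubstituted ring position and is para to the C11 oxygen, and polar conditions in the dark suppress benzylic bromination.

Step 6
Reactants: 7 14-bromo-11,12-dimethoxyabieta-8,11,13-triene
Product: 8 14-bromo-11,12-dimethoxyabieta-8,11,13-trien-7-one
Conditions: CrO3, AcOH/H2O, rt
Reagents that add atoms: chromium trioxide O=[Cr](=O)=O
Why: Benzylic oxidation by chromic acid at C7, the methylene para to the C12 oxygen, as is usual for abieta-8,11,13-trienes; the isopropyl methine is shielded between bromine and methoxy, and the bromoarene is inert.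

Step 7
Reactants: 8 14-bromo-11,12-dimethoxyabieta-8,11,13-trien-7-one
Product: 9 14-bromo-7,7-(ethylenedioxy)-11,12-dimethoxyabieta-8,11,13-triene
Conditions: (Me3SiOCH2)2, Me3SiOTf (cat.), CH2Cl2, −78 to −20 °C
Reagents that add atoms: 1,2-bis(trimethylsilyloxy)ethane C[Si](C)(C)OCCO[Si](C)(C)C
Why: Acetalisation driven by formation of hexamethyldisiloxane, suited to a hindered, electron-rich aryl ketone; the dioxolane keeps the C7 oxygen from taking part in the later epoxide rearrangement.

Step 8
Reactants: 10 (1R,5R)-sabinene
Product: 11 sabina ketone, (1S,5R)-5-(propan-2-yl)bicyclo[3.1.0]hexan-2-one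
Conditions: O3, CH2Cl2/MeOH, −78 °C; then Me2S
Reagents that add atoms: ozone [O-][O+]=O
Why: Ozonolysis of the exocyclic alkene with reductive work-up; the cyclopropane is not attacked and both of its stereocentres are retained.

Step 9
Reactants: 11 sabina ketone
Product: 12 (E)-2-(thuj-4(10)-en-10-yl)-4,4,5,5-tetramethyl-1,3,2-dioxaborolane (boron cis to C3')
Conditions: CH2(Bpin)2, lithium 2,2,6,6-tetramethylpiperidide, THF, 0 °C; then 11, −78 °C to rt
Reagents that add atoms: bis(4,4,5,5-tetramethyl-1,3,2-dioxaborolan-2-yl)methane CC1(C)OB(CB2OC(C)(C)C(C)(C)O2)OC1(C)C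
Why: Boron–Wittig olefination: the lithiated geminal bis(boronate) adds to the ketone and the β-alkoxy boronate loses lithium pinacolborate by syn elimination; the cyclopropane carbon C5' next to the carbonyl cannot be deprotonated, so no stereocentre is at risk.

Step 10
Reactants: 9 14-bromo-7,7-(ethylenedioxy)-11,12-dimethoxyabieta-8,11,13-triene; 12 (E)-2-(thuj-4(10)-en-10-yl)-4,4,5,5-tetramethyl-1,3,2-dioxaborolane
Product: 13 (E)-14-(thuj-4'(10')-en-10'-yl)-7,7-(ethylenedioxy)-11,12-dimethoxyabieta-8,11,13-triene
Conditions: Pd(OAc)2 (5 mol%), SPhos, K3PO4, toluene/H2O, 90 °C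
Reagents that add atoms: none
Why: Suzuki–Miyaura coupling forms C14–C10'; the dialkylbiarylphosphine is suited to doubly ortho-substituted aryl bromides and the alkenyl boronate transfers with retention of geometry. Dioxolane, ethers and cyclopropane are inert to zerovalent palladium and phosphate.

Step 11
Reactants: 13 (E)-14-(thuj-4'(10')-en-10'-yl)-7,7-(ethylenedioxy)-11,12-dimethoxyabieta-8,11,13-triene
Product: 14 4',10'-epoxide of 13 (epoxide oxygen anti to C6')
Conditions: dimethyldioxirane, acetone/CH2Cl2, −20 °C
Reagents that add atoms: dimethyldioxirane CC1(C)OO1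
Why: Epoxidation from the convex face of the bicyclo[3.1.0]hexane, anti to the cyclopropane methylene, the face this ring system offers to electrophiles, so the oxygen on C4' is anti to C6'. Neutral conditions preserve the acid-labile epoxide and the dioxolane.

Step 12
Reactants: 14 4',10'-epoxide of 13
Product: 16 14-(4'-formylthujan-4'-yl)-11,12-dimethoxyabieta-8,11,13-trien-7-one (C14 cis to C6'), via dioxolane aldehyde 15 (not isolated)
Conditions: MeAl(OC6H2-2,6-tBu2-4-Br)2 (2 equiv), CH2Cl2, −78 °C; then 1 M HCl, THF, rt
Reagents that add atoms: water O
Why: Meinwald rearrangement: the bulky aluminium Lewis acid opens the epoxide at C4' (tertiary and cyclopropylcarbinyl-stabilised, while the twisted arene cannot stabilise C10'), and the electron-rich aryl group migrates from C10' to C4' anti to the departing oxygen. This places C14 syn to C6' and makes C10' the aldehyde; the bulk on oxygen disfavours the competing hydride shift, and dilute HCl then hydrolyses the aryl dioxolane without touching the non-enolisable aldehyde or the cyclopropane.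

Step 13
Reactants: 16 14-(4'-formylthujan-4'-yl)-11,12-dimethoxyabieta-8,11,13-trien-7-one
Product: 17 ring D-closed 7α,10'α-diol (11,12-dimethoxy; C7–C10' bond formed)
Conditions: SmI2 (2.5 equiv), t-BuOH (2 equiv), THF (0.005 M), −78 to 0 °C; aq. NH4Cl
Reagents that add atoms: none
Why: Divalent samarium transfers one electron to a carbonyl group (most likely the conjugated C7 ketone; the result is the same if the aldehyde is reduced first) and the ketyl carbon adds to the second carbonyl held on the same trivalent samarium; a second electron reduces the oxygen radical to the samarium diolate, which is protonated on work-up. The closest known reaction type is the SmI2-promoted intramolecular ketone–aldehyde pinacol coupling to cis-cyclopentane-1,2-diols. Ring D closes 5-exo-trig, with C7 and C10' held within bonding distance on the neighbouring arene carbons C8 and C14. At C7 the trans A/B fusion fixes the half-chair of ring B with C6 above the arene plane, so C10' must enter pseudo-equatorially in that plane and the oxygen ends pseudo-axial on the α face. At C10' chelation of both oxygens on one trivalent samarium forces the cis diol, that is the α hydroxyl of the target. The step needs cyclisation to beat simple reduction and intermolecular coupling, which proximity, high dilution and a weak proton source should secure. It also needs the cyclopropane to stay closed, which holds because the ketyl at C10' is separated from it by the quaternary C4'. The aryl methyl ethers are not reduced.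

Step 14
Reactants: 17 ring D-closed 7α,10'α-diol (11,12-dimethoxy)
Product: 19 CNP0114174.1 (target quinone methide), via catechol triol 18 (not isolated)
Conditions: BBr3 (5 equiv), 2,6-di-tert-butyl-4-methylpyridine, CH2Cl2, −78 to −20 °C; aq. NaHCO3; then pyridinium p-toluenesulfonate (cat.), CH2Cl2, 0 °C, argon
Reagents that add atoms: none
Why: BBr3 first ties the cis-diol up as a cyclic borate, which holds back ionisation at C7, and then cleaves both out-of-plane aryl methyl ethers at low temperature while the hindered pyridine takes up HBr that could open the cyclopropane. After hydrolysis, trace acid ionises the tertiary para-hydroxybenzylic C7–OH and loss of the O12 proton gives the quinone methide (C7=C8, C12=O, C11 enol) with no redox step. C10', C4', C5', C1', C5 and C10 are not touched.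

## Compound list

1 | carnosic acid (11,12-dihydroxyabieta-8,11,13-trien-20-oic acid) | CC(C)c1cc2CC[C@H]3C(C)(C)CCC[C@]3(C(=O)O)c2c(O)c1O | starting material
2 | methyl 11,12-dimethoxyabieta-8,11,13-trien-20-oate | CC(C)c1cc2CC[C@H]3C(C)(C)CCC[C@]3(C(=O)OC)c2c(OC)c1OC | intermediate
3 | 11,12-dimethoxyabieta-8,11,13-trien-20-ol | CC(C)c1cc2CC[C@H]3C(C)(C)CCC[C@]3(CO)c2c(OC)c1OC | intermediate
4 | 11,12-dimethoxyabieta-8,11,13-trien-20-al | CC(C)c1cc2CC[C@H]3C(C)(C)CCC[C@]3(C=O)c2c(OC)c1OC | intermediate
5 | C20 hydrazone of 4 | CC(C)c1cc2CC[C@H]3C(C)(C)CCC[C@]3(/C=N/N)c2c(OC)c1OC | intermediate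
6 | 11,12-dimethoxyabieta-8,11,13-triene | CC(C)c1cc2CC[C@H]3C(C)(C)CCC[C@]3(C)c2c(OC)c1OC | intermediate
7 | 14-bromo-11,12-dimethoxyabieta-8,11,13-triene | CC(C)c1c(Br)c2CC[C@H]3C(C)(C)CCC[C@]3(C)c2c(OC)c1OC | intermediate
8 | 14-bromo-11,12-dimethoxyabieta-8,11,13-trien-7-one | CC(C)c1c(Br)c2C(=O)C[C@H]3C(C)(C)CCC[C@]3(C)c2c(OC)c1OC | intermediate
9 | 14-bromo-7,7-(ethylenedioxy)-11,12-dimethoxyabieta-8,11,13-triene | CC(C)c1c(Br)c2C3(OCCO3)C[C@H]4C(C)(C)CCC[C@]4(C)c2c(OC)c1OC | intermediate
10 | (1R,5R)-sabinene | C=C1CC[C@]2(C(C)C)C[C@@H]21 | starting material
11 | sabina ketone, (1S,5R)-5-(propan-2-yl)bicyclo[3.1.0]hexan-2-one | O=C1CC[C@]2(C(C)C)C[C@@H]21 | intermediate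
12 | (E)-2-(thuj-4(10)-en-10-yl)-4,4,5,5-tetramethyl-1,3,2-dioxaborolane, boron cis to C3' | CC1(C)OB(OC1(C)C)/C=C1\CC[C@]2(C(C)C)C[C@@H]21 | intermediate
13 | (E)-14-(thuj-4'(10')-en-10'-yl)-7,7-(ethylenedioxy)-11,12-dimethoxyabieta-8,11,13-triene, C14 cis to C3' | CC(C)c1c(/C=C5\CC[C@]6(C(C)C)C[C@@H]65)c2C3(OCCO3)C[C@H]4C(C)(C)CCC[C@]4(C)c2c(OC)c1OC | intermediate
14 | 4',10'-epoxide of 13, oxygen anti to C6' | CC(C)c1c([C@@H]7O[C@]78CC[C@]9(C(C)C)C[C@@H]98)c2C3(OCCO3)C[C@H]4C(C)(C)CCC[C@]4(C)c2c(OC)c1OC | intermediate
15 | 14-(4'-formylthujan-4'-yl)-7,7-(ethylenedioxy)-11,12-dimethoxyabieta-8,11,13-triene, C14 cis to C6' | CC(C)c1c(OC)c(OC)c2c(c1[C@]3(C=O)CC[C@]4(C(C)C)C[C@H]34)C5(OCCO5)C[C@H]6C(C)(C)CCC[C@]26C | intermediate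
16 | 14-(4'-formylthujan-4'-yl)-11,12-dimethoxyabieta-8,11,13-trien-7-one, C14 cis to C6' | CC(C)c1c(OC)c(OC)c2c(c1[C@]3(C=O)CC[C@]4(C(C)C)C[C@H]34)C(=O)C[C@H]5C(C)(C)CCC[C@]25C | intermediate
17 | ring D-closed 7α,10'α-dihydroxy-11,12-dimethoxy spiro adduct (cis-diol) | CC(C)c1c(OC)c(OC)c2c3c1[C@@]1(CC[C@]4(C(C)C)C[C@@H]41)[C@H](O)[C@@]3(O)C[C@H]1C(C)(C)CCC[C@]21C | intermediate
18 | 7α,10'α,11,12-tetrahydroxy spiro adduct (catechol triol) | CC(C)c1c(O)c(O)c2c3c1[C@@]1(CC[C@]4(C(C)C)C[C@@H]41)[C@H](O)[C@@]3(O)C[C@H]1C(C)(C)CCC[C@]21C | intermediate
19 | CNP0114174.1, 11,10'α-dihydroxy-12-oxo-abieta-7,9(11),13-triene spiro-fused to (1'R,5'S)-thujane through C14–C4' and C7–C10' | CC(C)C1=C2C3=C(C[C@H]4C(C)(C)CCC[C@]4(C)C3=C(O)C1=O)[C@@H](O)[C@]21CC[C@]2(C(C)C)C[C@@H]21 | target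

## Step count and least certain steps

Total: 14 steps. Longest linear sequence: 12 steps (from 1 through steps 1 to 7 and 10 to 14); steps 8 and 9 make the thujane partner from 10.

**Step 13 (key step).** The most likely failure is incomplete chelation control at C10', so that the hydroxyl is formed partly on the β face; simple reduction of one carbonyl before ring closure is the second risk and is answered by dilution.
- Fallback, setting out from 16 and returning at 17: set C10' by hydride delivery and not by the coupling itself.
- The crude mixture of 17 and its 10'β-hydroxy epimer F1 is oxidised at the only oxidisable carbinol (SO3·pyridine, DMSO, iPr2NEt, Parikh–Doering oxidation) to the 7α-hydroxy-10'-ketone F2.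
- F2 is reduced with LiBH(s-Bu)3 at −78 °C from the β face, anti to the pseudo-axial 7α oxygen, which gives 17.

**Step 12.** The most likely failure is hydride shift or opening of the cyclopropylcarbinyl system outrunning the aryl shift, made worse by the bulky dioxolane beside the migrating carbon, which may also ionise or take part under the Lewis acid.
- Fallback, setting out from 7 and 12 and returning at 16: carry out the aryl shift before any oxygen is placed on C7.
- Coupling of 7 with 12 under the conditions of step 10 gives (E)-14-(thuj-4'(10')-en-10'-yl)-11,12-dimethoxyabieta-8,11,13-triene F3.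
- Dimethyldioxirane gives its 4',10'-epoxide F4.
- The aluminium aryloxide of step 12 gives 14-(4'-formylthujan-4'-yl)-11,12-dimethoxyabieta-8,11,13-triene F5, now from a less crowded and more electron-rich arene.
- The aldehyde is masked as its 1,3-dioxolane F6 ((Me3SiOCH2)2, cat. Me3SiOTf).
- C7 is oxidised with the CrO3–3,5-dimethylpyrazole complex in CH2Cl2 at −20 °C to the 7-ketone F7, and dilute HCl releases 16.

**Step 10.** The most likely failure is slow oxidative addition and transmetalation at the doubly ortho-substituted C14–Br, with protodeboronation of the boronate taking over.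
- Fallback, setting out from 9 and 10 and returning at 13: replace the cross-coupling by carbonyl addition and dehydration.
- Hydroboration of 10 (9-borabicyclo[3.3.1]nonane, then NaOH/H2O2) gives thujan-10-ol F8, and Dess–Martin oxidation gives thujane-4-carbaldehyde F9; the configuration at C4' is of no consequence.
- Bromine–lithium exchange on 9 (t-BuLi, THF, −78 °C, then CeCl3) and addition to F9 gives the benzylic carbinol F10 as a mixture at C10'.
- Syn dehydration with methyl N-(triethylammoniumsulfonyl)carbamate (Burgess reagent) returns 13, C4' being the only β-carbon that bears hydrogen.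

**Step 14.** The most likely failure is acid-induced opening of the cyclopropane, or migration of the quinone methide double bond to C6–C7 during the Lewis-acid ether cleavage.
- Fallback, setting out from 8 and returning at 18: exchange the methyl ethers for benzyl ethers while the molecule is still robust, so that the last deprotection is neutral.
- BBr3 on 8 gives 14-bromo-11,12-dihydroxyabieta-8,11,13-trien-7-one F11, and BnBr/Cs2CO3 in DMF gives its bis(benzyl ether) F12.
- Steps 7 and 10 to 13 are then repeated unchanged and give in turn the dioxolane F13, the alkene F14, the epoxide F15, the dioxolane aldehyde F16 (not isolated), the keto aldehyde F17 and the ring D-closed cis-diol F18.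
- H2 over Pd/C in ethyl acetate removes both benzyl groups and gives 18, which the final operation of step 14 converts into 19.

## Further compounds

F1 | step 13 | 10'β-hydroxy epimer of 17 (trans-diol) | CC(C)c1c(OC)c(OC)c2c3c1[C@@]1(CC[C@]4(C(C)C)C[C@@H]41)[C@@H](O)[C@@]3(O)C[C@H]1C(C)(C)CCC[C@]21C
F2 | step 13 | 7α-hydroxy-10'-oxo ring D ketol | CC(C)c1c(OC)c(OC)c2c3c1[C@@]1(CC[C@]4(C(C)C)C[C@@H]41)C(=O)[C@@]3(O)C[C@H]1C(C)(C)CCC[C@]21C
F3 | step 12 | (E)-14-(thuj-4'(10')-en-10'-yl)-11,12-dimethoxyabieta-8,11,13-triene | CC(C)c1c(/C=C5\CC[C@]6(C(C)C)C[C@@H]65)c2CC[C@H]4C(C)(C)CCC[C@]4(C)c2c(OC)c1OC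
F4 | step 12 | 4',10'-epoxide of F3, oxygen anti to C6' | CC(C)c1c([C@@H]7O[C@]78CC[C@]9(C(C)C)C[C@@H]98)c2CC[C@H]4C(C)(C)CCC[C@]4(C)c2c(OC)c1OC
F5 | step 12 | 14-(4'-formylthujan-4'-yl)-11,12-dimethoxyabieta-8,11,13-triene | CC(C)c1c(OC)c(OC)c2c(c1[C@]3(C=O)CC[C@]4(C(C)C)C[C@H]34)CC[C@H]5C(C)(C)CCC[C@]25C
F6 | step 12 | 1,3-dioxolane of F5 at C10' | CC(C)c1c(OC)c(OC)c2c(c1[C@]3(C6OCCO6)CC[C@]4(C(C)C)C[C@H]34)CC[C@H]5C(C)(C)CCC[C@]25C
F7 | step 12 | 7-oxo derivative of F6 | CC(C)c1c(OC)c(OC)c2c(c1[C@]3(C6OCCO6)CC[C@]4(C(C)C)C[C@H]34)C(=O)C[C@H]5C(C)(C)CCC[C@]25C
F8 | step 10 | thujan-10-ol (major C4' epimer drawn) | OC[C@@H]1CC[C@]2(C(C)C)C[C@@H]21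
F9 | step 10 | thujane-4-carbaldehyde (major C4' epimer drawn) | O=C[C@@H]1CC[C@]2(C(C)C)C[C@@H]21
F10 | step 10 | 14-[hydroxy(thujan-4'-yl)methyl]-7,7-(ethylenedioxy)-11,12-dimethoxyabieta-8,11,13-triene (both C10' epimers) | CC(C)c1c(C(O)[C@@H]5CC[C@]6(C(C)C)C[C@@H]65)c2C3(OCCO3)C[C@H]4C(C)(C)CCC[C@]4(C)c2c(OC)c1OC
F11 | step 14 | 14-bromo-11,12-dihydroxyabieta-8,11,13-trien-7-one | CC(C)c1c(Br)c2C(=O)C[C@H]3C(C)(C)CCC[C@]3(C)c2c(O)c1O
F12 | step 14 | 11,12-bis(benzyloxy)-14-bromoabieta-8,11,13-trien-7-one | CC(C)c1c(Br)c2C(=O)C[C@H]3C(C)(C)CCC[C@]3(C)c2c(OCc4ccccc4)c1OCc5ccccc5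
F13 | step 14 | 11,12-bis(benzyloxy)-14-bromo-7,7-(ethylenedioxy)abieta-8,11,13-triene | CC(C)c1c(Br)c2C3(OCCO3)C[C@H]4C(C)(C)CCC[C@]4(C)c2c(OCc5ccccc5)c1OCc6ccccc6
F14 | step 14 | bis(benzyl ether) analogue of 13 | CC(C)c1c(/C=C5\CC[C@]6(C(C)C)C[C@@H]65)c2C3(OCCO3)C[C@H]4C(C)(C)CCC[C@]4(C)c2c(OCc7ccccc7)c1OCc8ccccc8
F15 | step 14 | bis(benzyl ether) analogue of 14 | CC(C)c1c([C@@H]7O[C@]78CC[C@]9(C(C)C)C[C@@H]98)c2C3(OCCO3)C[C@H]4C(C)(C)CCC[C@]4(C)c2c(OCc5ccccc5)c1OCc6ccccc6
F16 | step 14 | bis(benzyl ether) analogue of 15 | CC(C)c1c(OCc7ccccc7)c(OCc8ccccc8)c2c(c1[C@]3(C=O)CC[C@]4(C(C)C)C[C@H]34)C5(OCCO5)C[C@H]6C(C)(C)CCC[C@]26C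
F17 | step 14 | bis(benzyl ether) analogue of 16 | CC(C)c1c(OCc7ccccc7)c(OCc8ccccc8)c2c(c1[C@]3(C=O)CC[C@]4(C(C)C)C[C@H]34)C(=O)C[C@H]5C(C)(C)CCC[C@]25C
F18 | step 14 | bis(benzyl ether) analogue of 17 | CC(C)c1c(OCc5ccccc5)c(OCc6ccccc6)c2c3c1[C@@]1(CC[C@]4(C(C)C)C[C@@H]41)[C@H](O)[C@@]3(O)C[C@H]1C(C)(C)CCC[C@]21C
A1 | alternative 1 | 5,6-didehydro-11,12-dimethoxy spiro adduct, 10'-epi tert-butyldimethylsilyl ether | CC(C)c1c(OC)c(OC)c2c3c1[C@@]1(CC[C@]4(C(C)C)C[C@@H]41)[C@@H](O[Si](C)(C)C(C)(C)C)[C@@H]3C=C1C(C)(C)CCC[C@]21C
A2 | alternative 1 | 2-(trimethylsilyl)aryl triflate carrying the thujane, the 10'-silyloxy group and the trimethylcyclohexenyl diene | CC(C)c1c(OC)c(OC)c([Si](C)(C)C)c(OS(=O)(=O)C(F)(F)F)c1[C@@]1(CC[C@]2(C(C)C)C[C@@H]21)[C@@H](O[Si](C)(C)C(C)(C)C)/C=C/C1=C(C)CCCC1(C)C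
A3 | alternative 2 | 11,12-dihydroxy full skeleton with 7α-H and 10'α-OH | CC(C)c1c(O)c(O)c2c3c1[C@@]1(CC[C@]4(C(C)C)C[C@@H]41)[C@H](O)[C@H]3C[C@H]1C(C)(C)CCC[C@]21C
A4 | alternative 2 | C7-geranyl spiro-indane catechol | CC(C)c1c(O)c(O)cc2c1[C@@]1(CC[C@]3(C(C)C)C[C@@H]31)[C@H](O)[C@H]2C/C=C(\C)CCC=C(C)C
A5 | alternative 3 | spiro thujan-2'-one, 10'-triisopropylsilyl ether | CC(C)c1c(OC)c(OC)c2c3c1[C@@]1(CC(=O)[C@]4(C(C)C)C[C@@H]41)[C@H](O[Si](C(C)C)(C(C)C)C(C)C)[C@H]3C[C@H]1C(C)(C)CCC[C@]21C
A6 | alternative 3 | spiro 1'-isopropylcyclopent-1'(5')-en-2'-one, 10'-triisopropylsilyl ether | CC(C)c1c(OC)c(OC)c2c3c1[C@@]1(CC(=O)C(C(C)C)=C1)[C@H](O[Si](C(C)C)(C(C)C)C(C)C)[C@H]3C[C@H]1C(C)(C)CCC[C@]21C
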